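**Assumptions.** The skeleton is labelled with germacrane numbers (C6 = lactone O‑carbon, C7, C8 = ester carbon, C10 = quaternary ether carbon, C11 = spiro carbon, C13 = former exo‑methylene carbon). C1′–C4′ are the diene carbons of myrcene, with C2′ bearing the 4‑methylpent‑3‑enyl chain. The five starting materials in the list are taken as catalogue compounds.

**Retrosynthetic overview**
1. Spiro‑cyclohexene (C11) last: visible‑light, iodine‑atom‑relayed [4+2] of myrcene onto the exo‑methylene lactone (C13–C4′, then C11–C1′), giving the "1,3" regiochemistry that the thermal Diels–Alder disfavours.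
2. γ‑Lactone and ten‑membered ring together: intramolecular indium Barbier allylation of a (Z)‑enal by a (Z)‑2‑(bromomethyl)enoate (C6–C7), then lactonisation to the cis‑lactone.
3. Acrylate unit (C11–C13) added to a C7 aldehyde as a vinylalane; the angelate is installed early by Mitsunobu inversion at C8.
4. 3(2H)‑Furanone first: the acetylide of the silylated (Z)‑enynol opens an α‑hydroxy‑α‑methyl‑γ‑lactone, followed by 5‑endo oxa‑Michael closure.
5. C8 is bought (L‑glutamic‑acid‑derived (S)‑lactone) and relays to C10 (enolate methylation, then hydroxylation); C6/C7 follow from C8 and C11 from C7. Ring order: furanone → macrocycle + lactone → cyclohexene.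

**Route**

Step 1
Reactants: 1 (Z)-3-methylpent-2-en-4-yn-1-ol
Product: 2 (Z)-tert-butyl[(3-methylpent-2-en-4-yn-1-yl)oxy]diphenylsilane
Conditions: TBDPSCl, imidazole, CH2Cl2, 0 → 23 °C
Reagents that add atoms: tert-butyl(chloro)diphenylsilane, CC(C)(C)[Si](Cl)(c1ccccc1)c1ccccc1
Why: Imidazole-promoted silyl ether formation masks O6 so that only the tertiary alkoxide can attack the ynone in step 4; no stereocentre is involved and the Z-alkene is untouched.

Step 2
Reactants: 3 (S)-5-[(trityloxy)methyl]dihydrofuran-2(3H)-one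
Product: 4 (3R,5S)-3-methyl-5-[(trityloxy)methyl]dihydrofuran-2(3H)-one (trans)
Conditions: LiN(iPr)2, THF, −78 °C; MeI, −78 → −40 °C
Reagents that add atoms: iodomethane, CI
Why: Lactone enolate alkylation under 1,3-induction, in which MeI attacks the lithium enolate anti to the bulky trityloxymethyl group to give the trans (3R) methyl lactone.

Step 3
Reactants: 4 (3R,5S)-3-methyl-5-[(trityloxy)methyl]dihydrofuran-2(3H)-one
Product: 5 (3R,5S)-3-hydroxy-3-methyl-5-[(trityloxy)methyl]dihydrofuran-2(3H)-one (OH trans to the CH2OTr arm)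
Conditions: KN(SiMe3)2, THF, −78 °C; racemic 2-(phenylsulfonyl)-3-phenyloxaziridine; AcOH quench
Reagents that add atoms: 2-(phenylsulfonyl)-3-phenyloxaziridine, O=S(=O)(c1ccccc1)N1OC1c1ccccc1
Why: Davis oxaziridine hydroxylation of the tetrasubstituted potassium enolate again occurs anti to the C5 substituent, so the future C10 becomes (R) under control of the bought centre (future C8).

Step 4
Reactants: 5 (3R,5S)-3-hydroxy-3-methyl-5-[(trityloxy)methyl]dihydrofuran-2(3H)-one; 2 (Z)-tert-butyl[(3-methylpent-2-en-4-yn-1-yl)oxy]diphenylsilane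
Product: 7 (R)-5-[(Z)-4-(tert-butyldiphenylsilyloxy)but-2-en-2-yl]-2-[(S)-2-hydroxy-3-(trityloxy)propyl]-2-methylfuran-3(2H)-one, via open-chain hydroxy ynone 6 (not isolated)
Conditions: 2 (2.3 equiv), n-BuLi (2.2 equiv), THF, −78 °C; add 5, −78 → −20 °C; then MeOH, 23 °C
Reagents that add atoms: none
Why: Acetylide addition to the lactone stops at the hemiketal alkoxide, which opens to ynone 6 on MeOH quench, and the lithium methoxide formed drives 5-endo-dig oxa-Michael addition of the tertiary hydroxyl to give the 3(2H)-furanone without touching a stereocentre or the Z-alkene (O6 is silylated and cannot form a furan).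

Step 5
Reactants: 7 (R)-5-[(Z)-4-(tert-butyldiphenylsilyloxy)but-2-en-2-yl]-2-[(S)-2-hydroxy-3-(trityloxy)propyl]-2-methylfuran-3(2H)-one; 8 angelic acid, (Z)-2-methylbut-2-enoic acid
Product: 9 (R)-1-{(R)-5-[(Z)-4-(tert-butyldiphenylsilyloxy)but-2-en-2-yl]-2-methyl-3-oxo-2,3-dihydrofuran-2-yl}-3-(trityloxy)propan-2-yl (Z)-2-methylbut-2-enoate
Conditions: PPh3, DIAD, toluene, 0 → 23 °C
Reagents that add atoms: none
Why: Mitsunobu esterification displaces the oxyphosphonium by SN2 with clean inversion, turning the bought (S)-carbinol into the (R)-angelate needed at C8 under neutral conditions that do not isomerise angelate to tiglate.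

Step 6
Reactants: 9 (R)-1-{(R)-5-[(Z)-4-(tert-butyldiphenylsilyloxy)but-2-en-2-yl]-2-methyl-3-oxo-2,3-dihydrofuran-2-yl}-3-(trityloxy)propan-2-yl (Z)-2-methylbut-2-enoate
Product: 10 (R)-1-{(R)-5-[(Z)-4-(tert-butyldiphenylsilyloxy)but-2-en-2-yl]-2-methyl-3-oxo-2,3-dihydrofuran-2-yl}-3-hydroxypropan-2-yl (Z)-2-methylbut-2-enoate
Conditions: TsOH·H2O (0.1 equiv), MeOH/CH2Cl2 (1:1), 0 °C
Reagents that add atoms: none
Why: Acid-catalysed methanolysis of the trityl ether (SN1, trityl cation trapped as its methyl ether) frees the primary C7 hydroxyl while the TBDPS ether, angelate and furanone survive the brief cold acid.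

Step 7
Reactants: 10 (R)-1-{(R)-5-[(Z)-4-(tert-butyldiphenylsilyloxy)but-2-en-2-yl]-2-methyl-3-oxo-2,3-dihydrofuran-2-yl}-3-hydroxypropan-2-yl (Z)-2-methylbut-2-enoate
Product: 11 (R)-1-{(R)-5-[(Z)-4-(tert-butyldiphenylsilyloxy)but-2-en-2-yl]-2-methyl-3-oxo-2,3-dihydrofuran-2-yl}-3-oxopropan-2-yl (Z)-2-methylbut-2-enoate
Conditions: Dess–Martin periodinane, CH2Cl2, 0 → 23 °C; used crude
Reagents that add atoms: none
Why: Dess–Martin oxidation is non-basic, so the α-acyloxy aldehyde forms without epimerising C8.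

Step 8
Reactants: 11 (R)-1-{(R)-5-[(Z)-4-(tert-butyldiphenylsilyloxy)but-2-en-2-yl]-2-methyl-3-oxo-2,3-dihydrofuran-2-yl}-3-oxopropan-2-yl (Z)-2-methylbut-2-enoate; 12 methyl propiolate
Product: 13 methyl (3RS,4R)-4-[(Z)-2-methylbut-2-enoyloxy]-5-{(R)-5-[(Z)-4-(tert-butyldiphenylsilyloxy)but-2-en-2-yl]-2-methyl-3-oxo-2,3-dihydrofuran-2-yl}-3-hydroxy-2-methylidenepentanoate
Conditions: 12, iBu2AlH, NMO, THF, 0 °C, 1 h; then 11, 0 → 23 °C; Rochelle salt work-up
Reagents that add atoms: none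
Why: Hydroalumination of methyl propiolate gives the α-aluminated acrylate, which adds to the aldehyde as an amine-free equivalent of the Morita–Baylis–Hillman reaction (no enolisation of the α-acyloxy aldehyde, no acyl migration), and the new C7 carbinol forms as an epimer mixture that is erased in step 11.

Step 9
Reactants: 13 methyl (3RS,4R)-4-[(Z)-2-methylbut-2-enoyloxy]-5-{(R)-5-[(Z)-4-(tert-butyldiphenylsilyloxy)but-2-en-2-yl]-2-methyl-3-oxo-2,3-dihydrofuran-2-yl}-3-hydroxy-2-methylidenepentanoate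
Product: 14 methyl (3RS,4R)-4-[(Z)-2-methylbut-2-enoyloxy]-3-hydroxy-5-{(R)-5-[(Z)-4-hydroxybut-2-en-2-yl]-2-methyl-3-oxo-2,3-dihydrofuran-2-yl}-2-methylidenepentanoate
Conditions: HF·pyridine, pyridine, THF, 0 → 23 °C
Reagents that add atoms: none
Why: Fluoride cleaves the silyl ether through Si–F bond formation, and the pyridine buffer protects the esters and the allylic alcohol.

Step 10
Reactants: 14 methyl (3RS,4R)-4-[(Z)-2-methylbut-2-enoyloxy]-3-hydroxy-5-{(R)-5-[(Z)-4-hydroxybut-2-en-2-yl]-2-methyl-3-oxo-2,3-dihydrofuran-2-yl}-2-methylidenepentanoate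
Product: 15 methyl (3RS,4R)-4-[(Z)-2-methylbut-2-enoyloxy]-3-hydroxy-5-{(R)-2-methyl-3-oxo-5-[(Z)-4-oxobut-2-en-2-yl]-2,3-dihydrofuran-2-yl}-2-methylidenepentanoate
Conditions: TEMPO (0.1 equiv), PhI(OAc)2, CH2Cl2, 23 °C
Reagents that add atoms: none
Why: The oxoammonium (TEMPO/PhI(OAc)2) oxidation is selective for the primary allylic alcohol over the secondary one and does not isomerise Z-enals.

Step 11
Reactants: 15 methyl (3RS,4R)-4-[(Z)-2-methylbut-2-enoyloxy]-3-hydroxy-5-{(R)-2-methyl-3-oxo-5-[(Z)-4-oxobut-2-en-2-yl]-2,3-dihydrofuran-2-yl}-2-methylidenepentanoate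
Product: 16 methyl (2Z,4R)-2-(bromomethyl)-4-[(Z)-2-methylbut-2-enoyloxy]-5-{(R)-2-methyl-3-oxo-5-[(Z)-4-oxobut-2-en-2-yl]-2,3-dihydrofuran-2-yl}pent-2-enoate
Conditions: NBS and Me2S pre-mixed, CH2Cl2, −20 → 0 °C
Reagents that add atoms: N-bromosuccinimide, O=C1CCC(=O)N1Br
Why: The bromodimethylsulfonium reagent (Corey–Kim conditions) activates the Morita–Baylis–Hillman alcohol and bromide enters by SN2′ to give the thermodynamically preferred (Z)-2-(bromomethyl)enoate, which removes the C7 epimer mixture.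

Step 12
Reactants: 16 methyl (2Z,4R)-2-(bromomethyl)-4-[(Z)-2-methylbut-2-enoyloxy]-5-{(R)-2-methyl-3-oxo-5-[(Z)-4-oxobut-2-en-2-yl]-2,3-dihydrofuran-2-yl}pent-2-enoate
Product: 18 (6S,7R,8R,10R)-8-angeloyloxy-1-oxo-3,10-epoxygermacra-2,4Z,11(13)-trien-12,6-olide (H-6/H-7 cis), via macrocyclic hydroxy ester 17 (not isolated)
Conditions: indium powder, THF/H2O (3:1), 0.005 M, 23 °C; then TsOH·H2O (cat.), CH2Cl2, 23 °C
Reagents that add atoms: none
Why: Intramolecular indium Barbier allylation in which the (Z)-allylindium adds through C7 to the enal in a Zimmerman–Traxler chair (C5 equatorial, C8 axial) to give the 6,7-syn adduct and hence the cis-lactone, while the C8 centre (H eclipsing the alkene to avoid allylic 1,3-strain, C9 anti, acyloxy outside) directs attack to the face giving (6S,7S), and acid then closes the γ-lactone with loss of methanol.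

Step 13
Reactants: 18 (6S,7R,8R,10R)-8-angeloyloxy-1-oxo-3,10-epoxygermacra-2,4Z,11(13)-trien-12,6-olide; 19 myrcene
Product: 21 (6S,7R,8R,10R,11S)-8-angeloyloxy-1-oxo-3,10-epoxygermacra-2,4Z-dien-12,6-olide with C11 as spiro atom of the cyclohex-3-ene ring C11–C1′H2–C2′(4-methylpent-3-enyl)=C3′H–C4′H2–C13H2 (CNP0226905.2), via iodoallyl lactone enolate 20 (not isolated)
Conditions: 19 (5 equiv), Ru(bpz)3(PF6)2 (2 mol %), Bu4NI (20 mol %), MeCN (0.03 M), 455 nm LEDs, 25 °C, Ar
Reagents that add atoms: none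
Why: Proposed new method: photo-oxidation of iodide by excited Ru(bpz)3(PF6)2 gives an iodine atom that adds reversibly to the 1,1-disubstituted terminus C1′ of myrcene (the most stabilised, tertiary-ended allyl radical), the iodoallyl radical adds through its free primary terminus C4′ to the exocyclic methylene C13 of 18 (Giese step), the reduced photocatalyst turns the α-lactonyl radical into enolate 20, and 20 closes 6-exo-tet on the allylic iodide (C11–C1′) from the open H-7 face of the cis-fused lactone, which sets C11 (S) and returns iodide, so that the catalyst rather than the dienophile β-carbon occupies the nucleophilic diene terminus and the regiochemistry is the reverse of the thermal Diels–Alder; the closest known chemistry is the bromine- or thiyl-radical-catalysed [3+2] cycloaddition of vinylcyclopropanes and photoredox radical–polar crossover (Giese addition/alkylation) annulation.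

**Compound list**
1 | (Z)-3-methylpent-2-en-4-yn-1-ol | C#C/C(C)=C\CO | starting material
2 | (Z)-tert-butyl[(3-methylpent-2-en-4-yn-1-yl)oxy]diphenylsilane | C#C/C(C)=C\CO[Si](c1ccccc1)(c1ccccc1)C(C)(C)C | intermediate
3 | (S)-5-[(trityloxy)methyl]dihydrofuran-2(3H)-one | O=C1CC[C@@H](COC(c2ccccc2)(c2ccccc2)c2ccccc2)O1 | starting material
4 | (3R,5S)-3-methyl-5-[(trityloxy)methyl]dihydrofuran-2(3H)-one | O=C1[C@H](C)C[C@@H](COC(c2ccccc2)(c2ccccc2)c2ccccc2)O1 | intermediate
5 | (3R,5S)-3-hydroxy-3-methyl-5-[(trityloxy)methyl]dihydrofuran-2(3H)-one | O=C1[C@](C)(O)C[C@@H](COC(c2ccccc2)(c2ccccc2)c2ccccc2)O1 | intermediate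
6 | (2Z,7R,9S)-1-(tert-butyldiphenylsilyloxy)-7,9-dihydroxy-3,7-dimethyl-10-(trityloxy)dec-2-en-4-yn-6-one | C(OC(c1ccccc1)(c1ccccc1)c1ccccc1)[C@@H](O)C[C@@](C)(O)C(=O)C#C/C(C)=C\CO[Si](c1ccccc1)(c1ccccc1)C(C)(C)C | intermediate
7 | (R)-5-[(Z)-4-(tert-butyldiphenylsilyloxy)but-2-en-2-yl]-2-[(S)-2-hydroxy-3-(trityloxy)propyl]-2-methylfuran-3(2H)-one | C(OC(c1ccccc1)(c1ccccc1)c1ccccc1)[C@@H](O)C[C@@]1(C)OC(=CC1=O)/C(C)=C\CO[Si](c1ccccc1)(c1ccccc1)C(C)(C)C | intermediate
8 | angelic acid, (Z)-2-methylbut-2-enoic acid | C/C=C(/C)C(=O)O | starting material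
9 | (R)-1-{(R)-5-[(Z)-4-(tert-butyldiphenylsilyloxy)but-2-en-2-yl]-2-methyl-3-oxo-2,3-dihydrofuran-2-yl}-3-(trityloxy)propan-2-yl (Z)-2-methylbut-2-enoate | C(OC(c1ccccc1)(c1ccccc1)c1ccccc1)[C@H](OC(=O)/C(C)=C\C)C[C@@]1(C)OC(=CC1=O)/C(C)=C\CO[Si](c1ccccc1)(c1ccccc1)C(C)(C)C | intermediate
10 | (R)-1-{(R)-5-[(Z)-4-(tert-butyldiphenylsilyloxy)but-2-en-2-yl]-2-methyl-3-oxo-2,3-dihydrofuran-2-yl}-3-hydroxypropan-2-yl (Z)-2-methylbut-2-enoate | OC[C@H](OC(=O)/C(C)=C\C)C[C@@]1(C)OC(=CC1=O)/C(C)=C\CO[Si](c1ccccc1)(c1ccccc1)C(C)(C)C | intermediate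
11 | (R)-1-{(R)-5-[(Z)-4-(tert-butyldiphenylsilyloxy)but-2-en-2-yl]-2-methyl-3-oxo-2,3-dihydrofuran-2-yl}-3-oxopropan-2-yl (Z)-2-methylbut-2-enoate | O=C[C@H](OC(=O)/C(C)=C\C)C[C@@]1(C)OC(=CC1=O)/C(C)=C\CO[Si](c1ccccc1)(c1ccccc1)C(C)(C)C | intermediate
12 | methyl propiolate | C#CC(=O)OC | starting material
13 | methyl (3RS,4R)-4-[(Z)-2-methylbut-2-enoyloxy]-5-{(R)-5-[(Z)-4-(tert-butyldiphenylsilyloxy)but-2-en-2-yl]-2-methyl-3-oxo-2,3-dihydrofuran-2-yl}-3-hydroxy-2-methylidenepentanoate | C=C(C(=O)OC)C(O)[C@H](OC(=O)/C(C)=C\C)C[C@@]1(C)OC(=CC1=O)/C(C)=C\CO[Si](c1ccccc1)(c1ccccc1)C(C)(C)C | intermediate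
14 | methyl (3RS,4R)-4-[(Z)-2-methylbut-2-enoyloxy]-3-hydroxy-5-{(R)-5-[(Z)-4-hydroxybut-2-en-2-yl]-2-methyl-3-oxo-2,3-dihydrofuran-2-yl}-2-methylidenepentanoate | C=C(C(=O)OC)C(O)[C@H](OC(=O)/C(C)=C\C)C[C@@]1(C)OC(=CC1=O)/C(C)=C\CO | intermediate
15 | methyl (3RS,4R)-4-[(Z)-2-methylbut-2-enoyloxy]-3-hydroxy-5-{(R)-2-methyl-3-oxo-5-[(Z)-4-oxobut-2-en-2-yl]-2,3-dihydrofuran-2-yl}-2-methylidenepentanoate | C=C(C(=O)OC)C(O)[C@H](OC(=O)/C(C)=C\C)C[C@@]1(C)OC(=CC1=O)/C(C)=C\C=O | intermediate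
16 | methyl (2Z,4R)-2-(bromomethyl)-4-[(Z)-2-methylbut-2-enoyloxy]-5-{(R)-2-methyl-3-oxo-5-[(Z)-4-oxobut-2-en-2-yl]-2,3-dihydrofuran-2-yl}pent-2-enoate | BrC/C(C(=O)OC)=C\[C@H](OC(=O)/C(C)=C\C)C[C@@]1(C)OC(=CC1=O)/C(C)=C\C=O | intermediate
17 | methyl 2-[(6S,7S,8R,10R)-8-angeloyloxy-6-hydroxy-1-oxo-3,10-epoxygermacra-2,4Z-dien-7-yl]prop-2-enoate | C/C=C(/C)C(=O)O[C@@H]1C[C@@]2(C)OC(=CC2=O)/C(C)=C\[C@H](O)[C@@H]1C(=C)C(=O)OC | intermediate
18 | (6S,7R,8R,10R)-8-angeloyloxy-1-oxo-3,10-epoxygermacra-2,4Z,11(13)-trien-12,6-olide | C/C=C(/C)C(=O)O[C@@H]1C[C@@]2(C)OC(=CC2=O)/C(C)=C\[C@@H]2OC(=O)C(=C)[C@@H]21 | intermediate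
19 | myrcene, 7-methyl-3-methylideneocta-1,6-diene | C=CC(=C)CCC=C(C)C | starting material
20 | tetrabutylammonium enolate of the (Z)-allylic iodide adduct (C13–C4′ bond formed, C1′–I, lactone enolate at C11/C12) | CCCC[N+](CCCC)(CCCC)CCCC.C/C=C(/C)C(=O)O[C@@H]1C[C@@]2(C)OC(=CC2=O)/C(C)=C\[C@@H]2OC([O-])=C(CC/C=C(\CI)CCC=C(C)C)[C@@H]21 | intermediate
21 | CNP0226905.2, (6S,7R,8R,10R,11S)-8-angeloyloxy-1-oxo-3,10-epoxygermacra-2,4Z-dien-12,6-olide spiro-fused at C11 to 3-(4-methylpent-3-enyl)cyclohex-3-ene | C/C=C(/C)C(=O)O[C@@H]1C[C@@]2(C)OC(=CC2=O)/C(C)=C\[C@@H]2OC(=O)[C@]3(CCC=C(CCC=C(C)C)C3)[C@@H]21 | target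

**Step count.** 13 steps in total; the longest linear sequence is 12 steps (3 → 21, steps 2–13), with step 1 as a one-step side branch.

**Steps most likely to fail**

Step 13 (the proposed new annulation). Three things can go wrong. The stabilised iodoallyl radical may add too slowly to 18. Only the cisoid allylic iodide can close, so the route relies on the fast E/Z and 1,3-equilibration typical of allyl radicals and allylic iodides. Iodine atoms could also isomerise the angelate to the tiglate. The fallback sets out from 18 and comes back at 21 by the known thermal Diels–Alder reaction: 18 is heated in neat myrcene 19 (10 equiv, BHT, 90 °C, sealed tube, no Lewis acid). Addition again occurs on the H-7 face, but 21 is then the minor "1,3" regioisomer (roughly one part in three to four) next to the 1,4-isomer and has to be separated by preparative HPLC. This fallback makes no new compound (F0).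

Step 12 (indium macrocyclisation). The nine-atom ring closure may be slow. The allylindium may lose the C8 angelate by 1,4-elimination to a diene. The facial control by C8 rests on an acyclic model. The fallback sets out from 16 and comes back at 18 through a metal-free, closed-transition-state allylboration. Palladium-catalysed borylation of the allylic bromide (B2pin2, Pd2(dba)3 cat., THF, 23 °C) gives methyl (2E,4R)-4-[(Z)-2-methylbut-2-enoyloxy]-5-{(R)-2-methyl-3-oxo-5-[(Z)-4-oxobut-2-en-2-yl]-2,3-dihydrofuran-2-yl}-2-[(4,4,5,5-tetramethyl-1,3,2-dioxaborolan-2-yl)methyl]pent-2-enoate F1, which cannot β-eliminate. Sc(OTf)3 (10 mol %) in toluene at high dilution then triggers the intramolecular allylboration of the enal (chair transition state, the Z-boronate giving the syn adduct 17), and acid work-up lactonises 17 to 18.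

Step 5 (Mitsunobu with angelic acid). The carbinol is flanked by a CH2OTr group and a CH2 attached to a quaternary carbon, and angelic acid is a hindered, weakly acidic partner, so the oxyphosphonium may eliminate or simply not form. The fallback sets out from 7 and comes back at 9 by sulfonate displacement: MsCl/Et3N (CH2Cl2, 0 °C) gives (S)-1-{(R)-5-[(Z)-4-(tert-butyldiphenylsilyloxy)but-2-en-2-yl]-2-methyl-3-oxo-2,3-dihydrofuran-2-yl}-3-(trityloxy)propan-2-yl methanesulfonate F2. Caesium angelate (from 8 and Cs2CO3, with 18-crown-6 in DMF at 60 °C) then displaces the mesylate by SN2 with inversion to give 9.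

Further compounds
F0 | step 13 | none | none
F1 | step 12 | methyl (2E,4R)-4-[(Z)-2-methylbut-2-enoyloxy]-5-{(R)-2-methyl-3-oxo-5-[(Z)-4-oxobut-2-en-2-yl]-2,3-dihydrofuran-2-yl}-2-[(4,4,5,5-tetramethyl-1,3,2-dioxaborolan-2-yl)methyl]pent-2-enoate | CC1(C)OB(C/C(C(=O)OC)=C\[C@H](OC(=O)/C(C)=C\C)C[C@@]2(C)OC(=CC2=O)/C(C)=C\C=O)OC1(C)C
F2 | step 5 | (S)-1-{(R)-5-[(Z)-4-(tert-butyldiphenylsilyloxy)but-2-en-2-yl]-2-methyl-3-oxo-2,3-dihydrofuran-2-yl}-3-(trityloxy)propan-2-yl methanesulfonate | C(OC(c1ccccc1)(c1ccccc1)c1ccccc1)[C@@H](OS(C)(=O)=O)C[C@@]1(C)OC(=CC1=O)/C(C)=C\CO[Si](c1ccccc1)(c1ccccc1)C(C)(C)C
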